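**Retrosynthetic overview**
- The strategy rests on the γ-keto acid array HO2C–C2–Ca–Cb(=O)–aryl. It hangs on the quaternary carbon C2, flanked by O1 and C3, of the 2,3,4,7-tetrahydrooxepine ring O1–C2–C3–C4–C5=C6–C7. With Cb held as an (R)-benzylic alcohol, the array folds into a γ-aryl butyrolactone whose temporary centre directs the construction of C2.
- Late disconnections: aryl MOM ethers and PMB ester (acidolysis), coumarate ester (Mitsunobu), and the Cb ketone (oxidation of the alcohol freed when the lactone is hydrolysed).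
- Key disconnection C2–C3: a primary iodide alkylates the α-alkoxy lactone enolate intramolecularly. This closes the oxepine as a spirocycle on the lactone, with C3 anti to the aryl group.
- The O1–C7 ether joins an α-hydroxy-γ-aryl lactone (aldol, asymmetric transfer hydrogenation, lactonisation) to a Z-allylic bromide. The bromide's geometry is inherited from a side-chain-coupled dihydropyranone (Negishi coupling, reduction).
- Ring order: butyrolactone (step 3), then oxepine (step 12). The lactone ring is opened again in step 13.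

Key step: step 12

Remark: the lactone α-carbon (the future C2) is carried as a mixture of epimers up to the key step, because enolisation erases it. The labels O1, C2–C7, Ca and Cb follow the target throughout.

**Step 1**
Reactants: 1 2',5'-dihydroxyacetophenone
Product: 2 2',5'-bis(methoxymethoxy)acetophenone
Conditions: NaH, MOMCl, DMF, 0 °C to rt
Reagents that add atoms: chloromethyl methyl ether (MOMCl), COCCl
Why: Williamson-type O-alkylation of both phenoxides, with NaH used to break the hydrogen bond between the ortho phenol and the ketone, should install MOM acetals that tolerate every base, hydride and oxidant used before the last step.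

**Step 2**
Reactants: 2 2',5'-bis(methoxymethoxy)acetophenone; 3 ethyl glyoxylate (freshly distilled monomer)
Product: 5 ethyl 4-[2,5-bis(methoxymethoxy)phenyl]-2-hydroxy-4-oxobutanoate (racemic), via lithium enolate 4 (not isolated)
Conditions: LiN(SiMe3)2, THF, −78 °C; then 3, −78 °C; AcOH quench
Reagents that add atoms: none
Why: Crossed aldol addition of a methyl ketone lithium enolate to a non-enolisable, very electrophilic aldehyde should be clean at low temperature, and the carbinol centre is deliberately made racemic because step 12 erases it.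

**Step 3**
Reactants: 5 ethyl 4-[2,5-bis(methoxymethoxy)phenyl]-2-hydroxy-4-oxobutanoate
Product: 7 (5R)-5-[2,5-bis(methoxymethoxy)phenyl]-3-hydroxyoxolan-2-one (both C3 epimers), via dihydroxy ester 6 (not isolated)
Conditions: RuCl[(R,R)-TsDPEN](p-cymene) (1 mol%), HCO2H/Et3N (5:2), EtOAc, 30 °C; then PPTS (cat.), toluene, 60 °C
Reagents that add atoms: none
Why: Noyori–Ikariya asymmetric transfer hydrogenation of the aryl alkyl ketone sets Cb under catalyst control, the (R,R)-ligand delivering hydride to the face that gives the (R)-benzylic alcohol as it does for acetophenone, after which the γ-hydroxy ester closes to the five-membered lactone by acid-catalysed transesterification.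

**Step 4**
Reactants: 8 5-bromo-2-methylpent-2-ene
Product: 10 (E)-5-bromo-2-methylpent-2-en-1-ol, via over-oxidised enal 9 (not isolated)
Conditions: SeO2 (cat.), t-BuOOH, CH2Cl2, 0 °C to rt; then NaBH4, MeOH, 0 °C
Reagents that add atoms: tert-butyl hydroperoxide, CC(C)(C)OO (source of the new oxygen, passed on by the catalyst selenium dioxide, O=[Se]=O)
Why: Catalytic SeO2 allylic oxidation (ene reaction followed by a [2,3]-sigmatropic shift) attacks the methyl group trans to the chain and so should give the (E)-allylic alcohol, while borohydride returns the over-oxidised enal to the alcohol without touching the primary bromide.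

**Step 5**
Reactants: 10 (E)-5-bromo-2-methylpent-2-en-1-ol
Product: 11 [(E)-5-bromo-2-methylpent-2-enyl]oxy-tert-butyldimethylsilane
Conditions: TBSCl, imidazole, CH2Cl2, 0 °C to rt
Reagents that add atoms: tert-butyldimethylsilyl chloride, CC(C)(C)[Si](C)(C)Cl
Why: Imidazole-promoted silylation of a primary alcohol is routine, and the TBS ether survives zinc insertion, hydride, silver oxide, amide base and hydroxide.

**Step 6**
Reactants: 12 5,6-dihydro-2H-pyran-2-one
Product: 14 3-bromo-5,6-dihydro-2H-pyran-2-one, via dibromolactone 13 (not isolated)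
Conditions: Br2, CH2Cl2, 0 °C to rt; then Et3N, rt
Reagents that add atoms: bromine, BrBr
Why: Bromine addition to the enoate alkene followed by amine-induced dehydrobromination, in which the acidic α-hydrogen is removed and the β-bromide leaves, is the standard bromination–elimination route to α-bromo enoates.

**Step 7**
Reactants: 11 [(E)-5-bromo-2-methylpent-2-enyl]oxy-tert-butyldimethylsilane; 14 3-bromo-5,6-dihydro-2H-pyran-2-one
Product: 16 3-[(E)-5-(tert-butyldimethylsilyloxy)-4-methylpent-3-enyl]-5,6-dihydro-2H-pyran-2-one, via alkylzinc bromide 15 (not isolated)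
Conditions: Zn dust, LiCl, THF, 50 °C; then 14, PdCl2(dppf) (3 mol%), THF, rt to 45 °C
Reagents that add atoms: none
Why: Negishi sp3–sp2 coupling should work because the electron-poor alkenyl bromide undergoes fast oxidative addition, the wide-bite-angle dppf ligand favours reductive elimination over β-hydride elimination, and an alkylzinc halide adds neither to the lactone carbonyl nor in conjugate fashion.

**Step 8**
Reactants: 16 3-[(E)-5-(tert-butyldimethylsilyloxy)-4-methylpent-3-enyl]-5,6-dihydro-2H-pyran-2-one
Product: 17 (Z)-2-[(E)-5-(tert-butyldimethylsilyloxy)-4-methylpent-3-enyl]pent-2-ene-1,5-diol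
Conditions: i-Bu2AlH (4.5 equiv), CH2Cl2, −78 to 0 °C; aq. potassium sodium tartrate
Reagents that add atoms: none
Why: Exhaustive 1,2-reduction of the unsaturated lactone by the electrophilic hydride i-Bu2AlH leaves the alkene untouched, so the cis relation of C7 and C4 imposed by the six-membered ring is transferred intact into the Z-diol.

**Step 9**
Reactants: 17 (Z)-2-[(E)-5-(tert-butyldimethylsilyloxy)-4-methylpent-3-enyl]pent-2-ene-1,5-diol
Product: 19 (3Z,7E)-4-(bromomethyl)-9-(tert-butyldimethylsilyloxy)-8-methylnona-3,7-dienyl methanesulfonate, via bis-mesylate 18 (not isolated)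
Conditions: MsCl, Et3N, THF, −45 °C; then LiBr, THF, 0 °C
Reagents that add atoms: methanesulfonyl chloride, CS(=O)(=O)Cl; lithium bromide, [Li+].[Br-]
Why: Fast mesylation caps both hydroxyls before either can cyclise onto the other, and SN2 displacement by bromide at 0 °C then takes only the much more reactive allylic mesylate without allylic transposition, so the two termini are told apart by reactivity and no protecting group is needed.

**Step 10**
Reactants: 7 (5R)-5-[2,5-bis(methoxymethoxy)phenyl]-3-hydroxyoxolan-2-one; 19 (3Z,7E)-4-(bromomethyl)-9-(tert-butyldimethylsilyloxy)-8-methylnona-3,7-dienyl methanesulfonate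
Product: 20 (5R)-5-[2,5-bis(methoxymethoxy)phenyl]-3-{[(Z)-5-(methanesulfonyloxy)-2-[(E)-4-methyl-5-(tert-butyldimethylsilyloxy)pent-3-enyl]pent-2-enyl]oxy}oxolan-2-one (both C3 epimers)
Conditions: Ag2O, 4 Å molecular sieves, CH2Cl2, dark, rt
Reagents that add atoms: none
Why: Purdie-type silver oxide etherification activates the allylic C–Br bond and takes up HBr without forming a free alkoxide, so the lactone stays closed, the primary mesylate is inert, and attack at the unhindered CH2 terminus C7 keeps the Z-trisubstituted alkene.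

**Step 11**
Reactants: 20 the ether mesylate
Product: 21 (5R)-5-[2,5-bis(methoxymethoxy)phenyl]-3-{[(Z)-5-iodo-2-[(E)-4-methyl-5-(tert-butyldimethylsilyloxy)pent-3-enyl]pent-2-enyl]oxy}oxolan-2-one (both C3 epimers)
Conditions: NaI, acetone, 50 °C
Reagents that add atoms: sodium iodide, [Na+].[I-]
Why: Finkelstein-type SN2 displacement of the primary mesylate, driven by precipitation of the sodium sulfonate, is safe here because no allylic halide remains that iodide could isomerise.

**Step 12**
Reactants: 21 the iodo lactone (both C3 epimers)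
Product: 23 (2R,5'R)-5'-[2,5-bis(methoxymethoxy)phenyl]-6-[(E)-4-methyl-5-(tert-butyldimethylsilyloxy)pent-3-enyl]-4,7-dihydro-3H-spiro[oxepine-2,3'-oxolan]-2'-one, via potassium enolate 22 (not isolated)
Conditions: KN(SiMe3)2 (1.1 equiv, slow addition), THF (0.004 M), −78 to −40 °C
Reagents that add atoms: none
Why: KN(SiMe3)2 removes the C2–H of both epimers, which thereby converge on one planar α-alkoxy lactone enolate whose carbon C2 displaces iodide from C3 in an intramolecular SN2 reaction. The closest known reaction types are the intramolecular alkylation of α-alkoxy ester and amide enolates used to build medium-ring ethers and the anti-selective alkylation of γ-substituted butyrolactone enolates. The oxepine closes in the 7-(enolexo)-exo-tet mode, helped by the cis C5=C6 alkene, which removes rotors from the tether and holds C3 near C2, while the lactone already present becomes the second ring of the spirocycle. The new quaternary centre C2 is controlled by the aryl group on Cb: the tether hangs from the in-plane oxygen O1 and could reach either face, but the face syn to the ortho-substituted aryl ring is shielded, so C3 should enter anti to it and (R)-Cb should give (R)-C2, any syn diastereomer being removed by chromatography here so that it cannot erode enantiopurity once Cb is oxidised. The step needs C-alkylation to outrun the [2,3]-Wittig shift of the allyloxy enolate and E2 loss of HI; the shift would have to join the fully substituted C2 to the substituted alkene terminus C5 and is slowed by that crowding, by the low temperature and by the absence of polar additives, while slow addition of barely more than one equivalent of hindered base leaves no free base for elimination. High dilution suppresses intermolecular alkylation and Claisen condensation.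

**Step 13**
Reactants: 23 the spirolactone
Product: 25 4-methoxybenzyl (2R)-2-{(2R)-2-[2,5-bis(methoxymethoxy)phenyl]-2-hydroxyethyl}-6-[(E)-4-methyl-5-(tert-butyldimethylsilyloxy)pent-3-enyl]-2,3,4,7-tetrahydrooxepine-2-carboxylate, via potassium carboxylate 24 (not isolated)
Conditions: KOH (1.1 equiv), THF/H2O, rt; evaporate to dryness (toluene azeotrope); PMBCl, Bu4NI (cat.), DMF, 0 °C to rt; used crude
Reagents that add atoms: potassium hydroxide, [K+].[OH-]; 4-methoxybenzyl chloride, COc1ccc(CCl)cc1
Why: Saponification by acyl–oxygen cleavage gives a carboxylate salt that cannot relactonise, and SN2 O-alkylation of the dry salt traps it as an ester while the neutral benzylic alcohol stays unalkylated and the quaternary C2 cannot epimerise.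

**Step 14**
Reactants: 25 the hydroxy PMB ester
Product: 26 4-methoxybenzyl (2R)-2-{2-[2,5-bis(methoxymethoxy)phenyl]-2-oxoethyl}-6-[(E)-4-methyl-5-(tert-butyldimethylsilyloxy)pent-3-enyl]-2,3,4,7-tetrahydrooxepine-2-carboxylate
Conditions: Dess–Martin periodinane, NaHCO3, CH2Cl2, 0 °C
Reagents that add atoms: none
Why: Buffered Dess–Martin oxidation of the secondary benzylic alcohol is fast enough to outrun relactonisation, spares the alkenes, acetals, silyl ether and ester, and removes the relay stereocentre now that it has done its work.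

**Step 15**
Reactants: 26 the keto PMB ester
Product: 27 4-methoxybenzyl (2R)-2-{2-[2,5-bis(methoxymethoxy)phenyl]-2-oxoethyl}-6-[(E)-5-hydroxy-4-methylpent-3-enyl]-2,3,4,7-tetrahydrooxepine-2-carboxylate
Conditions: HF·pyridine, pyridine, THF, 0 °C to rt
Reagents that add atoms: none
Why: Fluoride-driven desilylation of the primary allylic TBS ether is done with buffered HF·pyridine rather than a basic fluoride source, because the ketone now has the ring oxygen O1 on its β-carbon and base could trigger E1cB opening of the oxepine.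

**Step 16**
Reactants: 27 the allylic alcohol; 28 (E)-4-hydroxycinnamic acid (p-coumaric acid)
Product: 29 4-methoxybenzyl (2R)-2-{2-[2,5-bis(methoxymethoxy)phenyl]-2-oxoethyl}-6-[(E)-5-{[(E)-3-(4-hydroxyphenyl)prop-2-enoyl]oxy}-4-methylpent-3-enyl]-2,3,4,7-tetrahydrooxepine-2-carboxylate
Conditions: PPh3, DIAD, THF, 0 °C to rt
Reagents that add atoms: none
Why: In this Mitsunobu esterification the betaine deprotonates the carboxylic acid (pKa about 4.5) in preference to the phenol (pKa about 10), so the unprotected phenolic acid should attack the primary allylic alkoxyphosphonium ion through its carboxylate only, under neutral conditions that spare the β-alkoxy ketone.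

**Step 17**
Reactants: 29 the protected coumarate
Product: 30 (2R)-2-[2-(2,5-dihydroxyphenyl)-2-oxoethyl]-6-[(E)-5-{[(E)-3-(4-hydroxyphenyl)prop-2-enoyl]oxy}-4-methylpent-3-enyl]-2,3,4,7-tetrahydrooxepine-2-carboxylic acid (CNP0602535.1)
Conditions: TFA/CH2Cl2 (1:3), anisole, 0 °C to rt; aqueous work-up
Reagents that add atoms: none
Why: Global acidolysis cleaves the PMB ester through the 4-methoxybenzyl cation (trapped by anisole in a Friedel–Crafts reaction) and both aryl MOM acetals through their oxocarbenium ions, while each trisubstituted alkene is deactivated towards protonation by the allylic C–O bond next to its would-be cationic carbon and the quaternary C2 cannot be scrambled.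

**Compound list**
1 | 2',5'-dihydroxyacetophenone | CC(=O)c1cc(O)ccc1O | starting material
2 | 2',5'-bis(methoxymethoxy)acetophenone | CC(=O)c1cc(OCOC)ccc1OCOC | intermediate
3 | ethyl glyoxylate | CCOC(=O)C=O | starting material
4 | lithium 1-[2,5-bis(methoxymethoxy)phenyl]ethenolate | [Li]OC(=C)c1cc(OCOC)ccc1OCOC | intermediate
5 | ethyl 4-[2,5-bis(methoxymethoxy)phenyl]-2-hydroxy-4-oxobutanoate (racemic) | CCOC(=O)C(O)CC(=O)c1cc(OCOC)ccc1OCOC | intermediate
6 | ethyl (4R)-4-[2,5-bis(methoxymethoxy)phenyl]-2,4-dihydroxybutanoate (both C2 epimers) | CCOC(=O)C(O)C[C@H](c1cc(OCOC)ccc1OCOC)O | intermediate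
7 | (5R)-5-[2,5-bis(methoxymethoxy)phenyl]-3-hydroxyoxolan-2-one (both C3 epimers) | OC1C[C@H](c2cc(OCOC)ccc2OCOC)OC1=O | intermediate
8 | 5-bromo-2-methylpent-2-ene | CC(C)=CCCBr | starting material
9 | (E)-5-bromo-2-methylpent-2-enal | C/C(=C\CCBr)C=O | intermediate
10 | (E)-5-bromo-2-methylpent-2-en-1-ol | C/C(=C\CCBr)CO | intermediate
11 | [(E)-5-bromo-2-methylpent-2-enyl]oxy-tert-butyldimethylsilane | C/C(=C\CCBr)CO[Si](C)(C)C(C)(C)C | intermediate
12 | 5,6-dihydro-2H-pyran-2-one | O=C1C=CCCO1 | starting material
13 | 3,4-dibromooxan-2-one (trans, racemic) | O=C1OCCC(Br)C1Br | intermediate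
14 | 3-bromo-5,6-dihydro-2H-pyran-2-one | O=C1OCCC=C1Br | intermediate
15 | [(E)-5-(tert-butyldimethylsilyloxy)-4-methylpent-3-enyl]zinc bromide | C/C(=C\CC[Zn]Br)CO[Si](C)(C)C(C)(C)C | intermediate
16 | 3-[(E)-5-(tert-butyldimethylsilyloxy)-4-methylpent-3-enyl]-5,6-dihydro-2H-pyran-2-one | C/C(=C\CCC1=CCCOC1=O)CO[Si](C)(C)C(C)(C)C | intermediate
17 | (Z)-2-[(E)-5-(tert-butyldimethylsilyloxy)-4-methylpent-3-enyl]pent-2-ene-1,5-diol | C/C(=C\CC/C(=C/CCO)CO)CO[Si](C)(C)C(C)(C)C | intermediate
18 | bis(methanesulfonate) of diol 17 | C/C(=C\CC/C(=C/CCOS(C)(=O)=O)COS(C)(=O)=O)CO[Si](C)(C)C(C)(C)C | intermediate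
19 | (3Z,7E)-4-(bromomethyl)-9-(tert-butyldimethylsilyloxy)-8-methylnona-3,7-dienyl methanesulfonate | C/C(=C\CC/C(=C/CCOS(C)(=O)=O)CBr)CO[Si](C)(C)C(C)(C)C | intermediate
20 | (5R)-5-[2,5-bis(methoxymethoxy)phenyl]-3-{[(Z)-5-(methanesulfonyloxy)-2-[(E)-4-methyl-5-(tert-butyldimethylsilyloxy)pent-3-enyl]pent-2-enyl]oxy}oxolan-2-one (both C3 epimers) | C/C(=C\CC/C(=C/CCOS(C)(=O)=O)COC1C[C@H](c2cc(OCOC)ccc2OCOC)OC1=O)CO[Si](C)(C)C(C)(C)C | intermediate
21 | (5R)-5-[2,5-bis(methoxymethoxy)phenyl]-3-{[(Z)-5-iodo-2-[(E)-4-methyl-5-(tert-butyldimethylsilyloxy)pent-3-enyl]pent-2-enyl]oxy}oxolan-2-one (both C3 epimers) | C/C(=C\CC/C(=C/CCI)COC1C[C@H](c2cc(OCOC)ccc2OCOC)OC1=O)CO[Si](C)(C)C(C)(C)C | intermediate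
22 | potassium enolate of 21 | C/C(=C\CC/C(=C/CCI)COC1=C([O-])O[C@@H](c2cc(OCOC)ccc2OCOC)C1)CO[Si](C)(C)C(C)(C)C.[K+] | intermediate
23 | (2R,5'R)-5'-[2,5-bis(methoxymethoxy)phenyl]-6-[(E)-4-methyl-5-(tert-butyldimethylsilyloxy)pent-3-enyl]-4,7-dihydro-3H-spiro[oxepine-2,3'-oxolan]-2'-one | C/C(=C\CCC1=CCC[C@]2(C[C@H](c3cc(OCOC)ccc3OCOC)OC2=O)OC1)CO[Si](C)(C)C(C)(C)C | intermediate
24 | potassium (2R)-2-{(2R)-2-[2,5-bis(methoxymethoxy)phenyl]-2-hydroxyethyl}-6-[(E)-4-methyl-5-(tert-butyldimethylsilyloxy)pent-3-enyl]-2,3,4,7-tetrahydrooxepine-2-carboxylate | C/C(=C\CCC1=CCC[C@@](C[C@H](c2cc(OCOC)ccc2OCOC)O)(C(=O)[O-])OC1)CO[Si](C)(C)C(C)(C)C.[K+] | intermediate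
25 | 4-methoxybenzyl (2R)-2-{(2R)-2-[2,5-bis(methoxymethoxy)phenyl]-2-hydroxyethyl}-6-[(E)-4-methyl-5-(tert-butyldimethylsilyloxy)pent-3-enyl]-2,3,4,7-tetrahydrooxepine-2-carboxylate | C/C(=C\CCC1=CCC[C@@](C[C@H](c2cc(OCOC)ccc2OCOC)O)(C(=O)OCc3ccc(OC)cc3)OC1)CO[Si](C)(C)C(C)(C)C | intermediate
26 | 4-methoxybenzyl (2R)-2-{2-[2,5-bis(methoxymethoxy)phenyl]-2-oxoethyl}-6-[(E)-4-methyl-5-(tert-butyldimethylsilyloxy)pent-3-enyl]-2,3,4,7-tetrahydrooxepine-2-carboxylate | C/C(=C\CCC1=CCC[C@@](CC(=O)c2cc(OCOC)ccc2OCOC)(C(=O)OCc3ccc(OC)cc3)OC1)CO[Si](C)(C)C(C)(C)C | intermediate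
27 | 4-methoxybenzyl (2R)-2-{2-[2,5-bis(methoxymethoxy)phenyl]-2-oxoethyl}-6-[(E)-5-hydroxy-4-methylpent-3-enyl]-2,3,4,7-tetrahydrooxepine-2-carboxylate | C/C(=C\CCC1=CCC[C@@](CC(=O)c2cc(OCOC)ccc2OCOC)(C(=O)OCc3ccc(OC)cc3)OC1)CO | intermediate
28 | (E)-4-hydroxycinnamic acid (p-coumaric acid) | O=C(O)/C=C/c1ccc(O)cc1 | starting material
29 | 4-methoxybenzyl (2R)-2-{2-[2,5-bis(methoxymethoxy)phenyl]-2-oxoethyl}-6-[(E)-5-{[(E)-3-(4-hydroxyphenyl)prop-2-enoyl]oxy}-4-methylpent-3-enyl]-2,3,4,7-tetrahydrooxepine-2-carboxylate | C/C(=C\CCC1=CCC[C@@](CC(=O)c2cc(OCOC)ccc2OCOC)(C(=O)OCc3ccc(OC)cc3)OC1)COC(=O)/C=C/c1ccc(O)cc1 | intermediate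
30 | (2R)-2-[2-(2,5-dihydroxyphenyl)-2-oxoethyl]-6-[(E)-5-{[(E)-3-(4-hydroxyphenyl)prop-2-enoyl]oxy}-4-methylpent-3-enyl]-2,3,4,7-tetrahydrooxepine-2-carboxylic acid | C/C(=C\CCC1=CCC[C@@](CC(=O)c2cc(O)ccc2O)(C(=O)O)OC1)COC(=O)/C=C/c1ccc(O)cc1 | target

**Step count**
- Total: 17 steps.
- Longest linear sequence: 13 steps, from 8 through steps 4, 5 and 7–17.
- The lactone branch (steps 1–3) joins at step 10, and step 6 joins at step 7.

**Three steps most likely to fail**

**Step 12.**
- What may go wrong: a sigmatropic [2,3]-shift of the allyloxy enolate, base-induced loss of HI from the homoallylic iodide, a seven-membered closure slow enough for intermolecular reactions to take over, or a weak facial bias.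
- Fallback in outline: C2–C3 is made intermolecularly and the oxepine is closed by ring-closing metathesis at C5=C6. It sets out from 7 and 15 and returns at 23.
- Side-chain piece: alkylzinc bromide 15, made from 11 as in step 7, is coupled with commercial 2-bromoprop-2-en-1-ol (Pd(OAc)2, SPhos, THF, rt). This Negishi coupling tolerates the free hydroxyl and gives the 2-substituted allylic alcohol F1. An Appel reaction (CBr4, PPh3) converts F1 into the allylic bromide F2.
- Lactone piece: 7 is silylated (TBSCl, imidazole) to the α-silyloxy lactone F3. Its enolate (LiN(SiMe3)2, THF/DMPU) is alkylated with 4-iodobut-1-ene anti to the aryl group to give the quaternary lactone F4. Bu4NF/AcOH then frees the tertiary alcohol F5.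
- Union and closure: NaH and F2 in DMF give the diene ether F6. The second-generation Hoveyda–Grubbs catalyst in toluene closes the trisubstituted C5=C6 alkene to 23.
- Why it avoids the problem: no allyloxy enolate and no homoallylic halide occur on this path.

**Step 13.**
- What may go wrong: the lactone may re-close from the γ-hydroxy ester during alkylation or handling, favoured by the gem-disubstituent effect at C2, and the hindered carboxylate may alkylate sluggishly.
- Fallback in outline: a redox detour that never passes through a γ-hydroxy carboxyl derivative. It sets out from 23 and returns at 26.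
- Sequence: LiAlH4 (THF, 0 °C) reduces the lactone to the 1,4-diol F7. Swern oxidation, in which both alcohols are activated before Et3N is added so that no lactol can form, gives the keto aldehyde F8. Pinnick oxidation (NaClO2, NaH2PO4, 2-methylbut-2-ene) gives the keto acid F9. PMBCl with KHCO3 in DMF then esterifies F9 to 26.

**Step 17.**
- What may go wrong while the slower MOM ether is being removed: protonation of the alkenes, ionisation of the allylic ester, acid-catalysed β-elimination of O1, and capture of formaldehyde equivalents by the freed phenols.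
- Fallback in outline: the order of events is changed so that the MOM groups leave before the coumarate is attached, and without protic acid. It sets out from 27 and returns at 30.
- Sequence: TMSOTf and 2,2'-bipyridyl in CH2Cl2, followed by water, convert the aryl MOM ethers through their silyl ethers into the hydroquinone alcohol F10, with the PMB ester intact. Chemoselective Mitsunobu esterification with 28 (PPh3, DIAD) gives the PMB ester of the target, F11. A short treatment with dilute TFA and anisole at 0 °C, sufficient for a PMB ester alone, then gives 30.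

**Further compounds**
F1 | step 12 | (E)-7-(tert-butyldimethylsilyloxy)-6-methyl-2-methylidenehept-5-en-1-ol | C/C(=C\CCC(=C)CO)CO[Si](C)(C)C(C)(C)C
F2 | step 12 | [(E)-6-(bromomethyl)-2-methylhepta-2,6-dienyl]oxy-tert-butyldimethylsilane | C/C(=C\CCC(=C)CBr)CO[Si](C)(C)C(C)(C)C
F3 | step 12 | (5R)-5-[2,5-bis(methoxymethoxy)phenyl]-3-(tert-butyldimethylsilyloxy)oxolan-2-one (both C3 epimers) | CC(C)(C)[Si](C)(C)OC1C[C@H](c2cc(OCOC)ccc2OCOC)OC1=O
F4 | step 12 | (3R,5R)-5-[2,5-bis(methoxymethoxy)phenyl]-3-(but-3-enyl)-3-(tert-butyldimethylsilyloxy)oxolan-2-one | C=CCC[C@@]1(O[Si](C)(C)C(C)(C)C)C[C@H](c2cc(OCOC)ccc2OCOC)OC1=O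
F5 | step 12 | (3R,5R)-5-[2,5-bis(methoxymethoxy)phenyl]-3-(but-3-enyl)-3-hydroxyoxolan-2-one | C=CCC[C@@]1(O)C[C@H](c2cc(OCOC)ccc2OCOC)OC1=O
F6 | step 12 | (3R,5R)-5-[2,5-bis(methoxymethoxy)phenyl]-3-(but-3-enyl)-3-{[(E)-7-(tert-butyldimethylsilyloxy)-6-methyl-2-methylidenehept-5-enyl]oxy}oxolan-2-one | C/C(=C\CCC(=C)CO[C@]1(CCC=C)C[C@H](c2cc(OCOC)ccc2OCOC)OC1=O)CO[Si](C)(C)C(C)(C)C
F7 | step 13 | (1R)-1-[2,5-bis(methoxymethoxy)phenyl]-2-{(2R)-2-(hydroxymethyl)-6-[(E)-4-methyl-5-(tert-butyldimethylsilyloxy)pent-3-enyl]-2,3,4,7-tetrahydrooxepin-2-yl}ethanol | C/C(=C\CCC1=CCC[C@@](C[C@H](c2cc(OCOC)ccc2OCOC)O)(CO)OC1)CO[Si](C)(C)C(C)(C)C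
F8 | step 13 | (2R)-2-{2-[2,5-bis(methoxymethoxy)phenyl]-2-oxoethyl}-6-[(E)-4-methyl-5-(tert-butyldimethylsilyloxy)pent-3-enyl]-2,3,4,7-tetrahydrooxepine-2-carbaldehyde | C/C(=C\CCC1=CCC[C@@](CC(=O)c2cc(OCOC)ccc2OCOC)(C=O)OC1)CO[Si](C)(C)C(C)(C)C
F9 | step 13 | (2R)-2-{2-[2,5-bis(methoxymethoxy)phenyl]-2-oxoethyl}-6-[(E)-4-methyl-5-(tert-butyldimethylsilyloxy)pent-3-enyl]-2,3,4,7-tetrahydrooxepine-2-carboxylic acid | C/C(=C\CCC1=CCC[C@@](CC(=O)c2cc(OCOC)ccc2OCOC)(C(=O)O)OC1)CO[Si](C)(C)C(C)(C)C
F10 | step 17 | 4-methoxybenzyl (2R)-2-[2-(2,5-dihydroxyphenyl)-2-oxoethyl]-6-[(E)-5-hydroxy-4-methylpent-3-enyl]-2,3,4,7-tetrahydrooxepine-2-carboxylate | C/C(=C\CCC1=CCC[C@@](CC(=O)c2cc(O)ccc2O)(C(=O)OCc3ccc(OC)cc3)OC1)CO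
F11 | step 17 | 4-methoxybenzyl (2R)-2-[2-(2,5-dihydroxyphenyl)-2-oxoethyl]-6-[(E)-5-{[(E)-3-(4-hydroxyphenyl)prop-2-enoyl]oxy}-4-methylpent-3-enyl]-2,3,4,7-tetrahydrooxepine-2-carboxylate | C/C(=C\CCC1=CCC[C@@](CC(=O)c2cc(O)ccc2O)(C(=O)OCc3ccc(OC)cc3)OC1)COC(=O)/C=C/c1ccc(O)cc1
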